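**Retrosynthetic overview**
1. Last skeletal event: a 1,2-shift of the quaternary carbon C4 from C8 to C9 in a norbornene (bicyclo[2.2.1] → bicyclo[3.1.1]), driven by N2 loss and a silyl enol ether push. It contracts a five-membered carbocycle to the cyclobutane and expands the cyclopentene to the cyclohexenone.
2. The norbornene comes from an intramolecular Diels–Alder reaction of a 2-silyloxycyclopentadiene with a tethered (E)-nitroalkene (bonds C5–C10 and C8–C9; also closes the seven-membered carbocycle). Nitro → amine supplies the leaving group.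
3. Side chain: nitroalkene from a terminal vinyl group; both senecioates sit on an anti-1,3-diol made by a reagent-controlled methyl-ketone aldol (C1) and a 1,3-anti reduction (C3).
4. Cyclopentenone with the quaternary C4: enantiogroup-selective aldol condensation of an achiral triketone made from 3-methylpentane-2,4-dione and chloroacetone.
5. Ring order: cyclopentenone → seven-membered ring plus norbornene (one step) → cyclobutane/cyclohexenone (1,2-shift).

Skeleton numbering used below: C1 = CH(O) next to CMe2; C2 = CH2; C3 = CH(O) next to C4; C4 = quaternary C–Me; C5 = CH next to the ketone; C6 = C=O; C7 = =CH; C8 = =C(Me); C9 = CH next to C8; C10 = CH next to CMe2; C11 = CMe2 (target cyclobutane: C4–C5–C10–C9).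

Assumption: 2,2-dimethylbut-3-enal is bought (otherwise one oxidation from commercial 2,2-dimethylbut-3-en-1-ol).

**Route**

Step 1
Reactants: 1 3-methylpentane-2,4-dione; 2 chloroacetone (1-chloropropan-2-one)
Product: 3 3-acetyl-3-methylhexane-2,5-dione
Conditions: K2CO3, NaI (cat.), acetone, reflux
Reagents that add atoms: none
Why: SN2 C-alkylation of the 2-methyl-1,3-diketone enolate (Finkelstein-activated halo ketone) builds the future C4 as a prochiral quaternary carbon with two enantiotopic acetyl groups; no stereocentre yet.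

Step 2
Reactants: 3 3-acetyl-3-methylhexane-2,5-dione
Product: 4 (S)-4-acetyl-3,4-dimethylcyclopent-2-en-1-one
Conditions: 9-amino-9-deoxy-epi-quinine or 9-amino-9-deoxy-epi-quinidine (10 mol %; pseudo-enantiomer chosen for (S)-4), CF3CO2H (20 mol %), toluene, 40 °C
Reagents that add atoms: none
Why: Hajos–Parrish-type amine-catalysed intramolecular aldol condensation in which, under enamine catalysis, the CH3 of the unhindered acetonyl ketone attacks one of the two enantiotopic acetyl carbonyls, so the chiral primary ammonium catalyst sets C4 (S) by enantiogroup selection and dehydration gives the first ring (the first run settles the choice of pseudo-enantiomer).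

Step 3
Reactants: 4 (S)-4-acetyl-3,4-dimethylcyclopent-2-en-1-one; 5 2,2-dimethylbut-3-enal
Product: 7 (4S)-4-[(3R)-3-hydroxy-4,4-dimethylhex-5-enoyl]-3,4-dimethylcyclopent-2-en-1-one, via diisopinocampheylboron enolate 6 (not isolated)
Conditions: (–)-Ipc2BCl (B-chlorodiisopinocampheylborane), Et3N, Et2O, 0 °C; 5, –78 → –20 °C; MeOH, pH 7 buffer, H2O2, 0 °C
Reagents that add atoms: none
Why: Paterson boron aldol, in which (–)-Ipc2BCl enolises only the methyl ketone (the neopentyl ring CH2 of the enone is left alone) and the isopinocampheyl ligands direct re-face attack on the aldehyde to set C1 (R) by reagent control; the minor C1 epimer is a diastereomer and is removed on silica.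

Step 4
Reactants: 7 (4S)-4-[(3R)-3-hydroxy-4,4-dimethylhex-5-enoyl]-3,4-dimethylcyclopent-2-en-1-one
Product: 8 (4S)-4-[(1R,3R)-1,3-dihydroxy-4,4-dimethylhex-5-en-1-yl]-3,4-dimethylcyclopent-2-en-1-one
Conditions: Me4NBH(OAc)3, MeCN/AcOH 1:1, –30 °C
Reagents that add atoms: none
Why: Evans–Saksena 1,3-anti reduction, in which the C1 hydroxyl binds boron and hydride is delivered intramolecularly through a chair transition state to set C3 (R) anti to C1; the enone carbonyl has no directing hydroxyl and is not reduced.

Step 5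
Reactants: 8 (4S)-4-[(1R,3R)-1,3-dihydroxy-4,4-dimethylhex-5-en-1-yl]-3,4-dimethylcyclopent-2-en-1-one; 9 3-methylbut-2-enoyl chloride (senecioyl chloride)
Product: 10 (1R,3R)-1-[(1S)-1,2-dimethyl-4-oxocyclopent-2-en-1-yl]-4,4-dimethylhex-5-ene-1,3-diyl bis(3-methylbut-2-enoate)
Conditions: 9 (3 equiv), pyridine, 4-(dimethylamino)pyridine (cat.), CH2Cl2, 0 °C → rt
Reagents that add atoms: none
Why: Nucleophile-catalysed acylation of both hindered secondary alcohols with retention at C1 and C3; pyridine instead of Et3N avoids vinylketene formation and deconjugation of the senecioyl unit.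

Step 6
Reactants: 10 (1R,3R)-1-[(1S)-1,2-dimethyl-4-oxocyclopent-2-en-1-yl]-4,4-dimethylhex-5-ene-1,3-diyl bis(3-methylbut-2-enoate)
Product: 11 (1R,3R,5E)-1-[(1S)-1,2-dimethyl-4-oxocyclopent-2-en-1-yl]-4,4-dimethyl-6-nitrohex-5-ene-1,3-diyl bis(3-methylbut-2-enoate)
Conditions: AgNO2, TEMPO (2,2,6,6-tetramethylpiperidin-1-oxyl, 0.4 equiv), 4 Å MS, ClCH2CH2Cl, 70 °C
Reagents that add atoms: silver nitrite, [Ag+].[O-]N=O
Why: Radical nitration–elimination of an alkene (NO2 radical addition, nitroxyl-mediated loss of H) is E-selective and picks the only electron-rich, unhindered C=C, the enone and senecioate alkenes being electron-poor, and C11 has no allylic H so the nitroalkene cannot isomerise.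

Step 7
Reactants: 11 (1R,3R,5E)-1-[(1S)-1,2-dimethyl-4-oxocyclopent-2-en-1-yl]-4,4-dimethyl-6-nitrohex-5-ene-1,3-diyl bis(3-methylbut-2-enoate)
Product: 13 endo-nitro norbornene silyl enol ether (1R,3R,4S,5R,8R,9S,10S; new bonds C5–C10 and C8–C9; C6(OTIPS)=C7; C8 bridgehead methyl; NO2 endo on C9; C11 exo on C10), via silyl dienol ether 12 (not isolated)
Conditions: TIPSOTf, Et3N, CH2Cl2, 0 °C; then toluene, 50 °C
Reagents that add atoms: triisopropylsilyl trifluoromethanesulfonate, CC(C)[Si](OS(=O)(=O)C(F)(F)F)(C(C)C)C(C)C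
Why: Soft enolisation at the α′ CH2 (C5) gives the 5,5-disubstituted 2-silyloxycyclopentadiene 12, which undergoes an intramolecular Diels–Alder reaction with the nitroalkene; the tether forces addition on the C3 face of C4 with C11 exo, the 2-silyloxy and 4-methyl groups both direct C10 to C5 and the nitro carbon C9 to C8, and the E geometry places NO2 endo, so C5, C8, C9 and C10 all follow from C4.

Step 8
Reactants: 13 endo-nitro norbornene silyl enol ether
Product: 14 endo-amino norbornene silyl enol ether (1R,3R,4S,5R,8R,9S,10S; NH2 endo on C9)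
Conditions: Al(Hg) (Al foil, HgCl2), THF/H2O 10:1, 0 °C → rt
Reagents that add atoms: none
Why: Neutral dissolving-metal reduction of the secondary nitro group to the primary amine with retention at C9; the silyl enol ether, the esters and the enoate C=C bonds tolerate these neutral, non-hydridic conditions.

Step 9
Reactants: 14 endo-amino norbornene silyl enol ether
Product: 16 target CNP0105062.1 (1R,3R,4R,5R,9R,10S), via endo-diazonium acetate 15 (not isolated)
Conditions: t-BuONO, AcOH, CH2Cl2, –20 °C → rt
Reagents that add atoms: none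
Why: Proposed new method: a vinylogous Tiffeneau–Demjanov (semipinacol) ring contraction, in which aprotic diazotisation gives diazonium 15 whose C9–N bond is antiperiplanar (about 155°) to the C8–C4 bridge bond, so N2 leaves with a 1,2-shift of C4 from C8 to C9 (inversion at C9, retention at C4) while the charge developing at C8 is absorbed through C7=C6 by the silyloxy group as a silyl oxocarbenium that acetate desilylates to the enone; N2 loss and enone formation pay for the cyclobutane strain, the enol ether π bond is syn to the leaving group and cannot displace it itself, and the cage has only one possible relative configuration; the closest known chemistry is the Tiffeneau–Demjanov/semipinacol deamination of β-amino alcohols and semipinacol ring contractions of bicyclic diol monosulfonates, here relayed through a C=C bond.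

**Compound list**
1 | 3-methylpentane-2,4-dione | CC(=O)C(C)C(C)=O | starting material
2 | chloroacetone | CC(=O)CCl | starting material
3 | 3-acetyl-3-methylhexane-2,5-dione | CC(=O)CC(C)(C(C)=O)C(C)=O | intermediate
4 | (S)-4-acetyl-3,4-dimethylcyclopent-2-en-1-one | O=C1C=C(C)[C@@](C)(C(C)=O)C1 | intermediate
5 | 2,2-dimethylbut-3-enal | C=CC(C)(C)C=O | starting material
6 | di[(–)-isopinocampheyl]boron enolate of the acetyl group of 4 | O=C1C=C(C)[C@@](C)(C(=C)OB([C@@H]2C[C@@H]3C[C@H]([C@H]2C)C3(C)C)[C@@H]2C[C@@H]3C[C@H]([C@H]2C)C3(C)C)C1 | intermediate (not isolated)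
7 | (4S)-4-[(3R)-3-hydroxy-4,4-dimethylhex-5-enoyl]-3,4-dimethylcyclopent-2-en-1-one | O=C1C=C(C)[C@@](C)(C(=O)C[C@@H](O)C(C)(C)C=C)C1 | intermediate
8 | (4S)-4-[(1R,3R)-1,3-dihydroxy-4,4-dimethylhex-5-en-1-yl]-3,4-dimethylcyclopent-2-en-1-one | O=C1C=C(C)[C@@](C)([C@H](O)C[C@@H](O)C(C)(C)C=C)C1 | intermediate
9 | 3-methylbut-2-enoyl chloride | CC(C)=CC(Cl)=O | starting material
10 | (1R,3R)-1-[(1S)-1,2-dimethyl-4-oxocyclopent-2-en-1-yl]-4,4-dimethylhex-5-ene-1,3-diyl bis(3-methylbut-2-enoate) | O=C1C=C(C)[C@@](C)([C@H](OC(=O)C=C(C)C)C[C@@H](OC(=O)C=C(C)C)C(C)(C)C=C)C1 | intermediate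
11 | (1R,3R,5E)-1-[(1S)-1,2-dimethyl-4-oxocyclopent-2-en-1-yl]-4,4-dimethyl-6-nitrohex-5-ene-1,3-diyl bis(3-methylbut-2-enoate) | O=C1C=C(C)[C@@](C)([C@H](OC(=O)C=C(C)C)C[C@@H](OC(=O)C=C(C)C)C(C)(C)/C=C/[N+](=O)[O-])C1 | intermediate
12 | (1R,3R,5E)-1-[(1S)-1,2-dimethyl-4-(triisopropylsilyloxy)cyclopenta-2,4-dien-1-yl]-4,4-dimethyl-6-nitrohex-5-ene-1,3-diyl bis(3-methylbut-2-enoate) | CC1=CC(O[Si](C(C)C)(C(C)C)C(C)C)=C[C@]1(C)[C@H](OC(=O)C=C(C)C)C[C@@H](OC(=O)C=C(C)C)C(C)(C)/C=C/[N+](=O)[O-] | intermediate (not isolated)
13 | endo-nitro norbornene silyl enol ether, (1R,3R,4S,5R,8R,9S,10S): norbornene with bridgeheads C5 (H) and C8 (Me), C6(OTIPS)=C7, bridge C4 (Me anti, C3 syn to the C9–C10 bridge), NO2 endo on C9, C11 exo on C10, seven-membered ring C4–C3–C2–C1–C11–C10–C5, senecioates on C1 and C3 | C[C@@]12C=C(O[Si](C(C)C)(C(C)C)C(C)C)[C@H]3[C@]1(C)[C@H](OC(=O)C=C(C)C)C[C@@H](OC(=O)C=C(C)C)C(C)(C)[C@H]3[C@@H]2[N+](=O)[O-] | intermediate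
14 | endo-amino norbornene silyl enol ether, (1R,3R,4S,5R,8R,9S,10S): as 13 with NH2 in place of NO2 | C[C@@]12C=C(O[Si](C(C)C)(C(C)C)C(C)C)[C@H]3[C@]1(C)[C@H](OC(=O)C=C(C)C)C[C@@H](OC(=O)C=C(C)C)C(C)(C)[C@H]3[C@@H]2N | intermediate
15 | endo-diazonium acetate of 14 | C[C@@]12C=C(O[Si](C(C)C)(C(C)C)C(C)C)[C@H]3[C@]1(C)[C@H](OC(=O)C=C(C)C)C[C@@H](OC(=O)C=C(C)C)C(C)(C)[C@H]3[C@@H]2[N+]#N.CC(=O)[O-] | intermediate (not isolated)
16 | CNP0105062.1, (1R,3R,4R,5R,9R,10S): cyclobutane C4–C5–C10–C9, enone C6(=O)–C7=C8(Me) bridging C5 and C9, chain C3–C2–C1–C11 bridging C4 and C10, 1,3-bis(3-methylbut-2-enoate) | CC(C)=CC(=O)O[C@@H]1C[C@@H](OC(=O)C=C(C)C)[C@@]2(C)[C@@H]3C(=O)C=C(C)[C@H]2[C@@H]3C1(C)C | target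

**Totals**
Total steps: 9. Longest linear sequence: 9 steps (1 and 2 → 16).

**Steps most likely to fail**

Step 2. The five-membered enamine aldol closure is slow, retro-Claisen cleavage of the 1,3-diketone can compete, and the level of enantiogroup selection on this acyclic triketone is untested. Fallback: starting from 3, cyclise without asymmetric induction (pyrrolidine, AcOH, toluene, 80 °C) to the racemate, that is 4 together with (R)-4-acetyl-3,4-dimethylcyclopent-2-en-1-one F1. The racemate is put through the step 3 aldol, whose reagent control gives the (3R)-carbinol in both series, so 7 is formed next to its C4 epimer (4R)-4-[(3R)-3-hydroxy-4,4-dimethylhex-5-enoyl]-3,4-dimethylcyclopent-2-en-1-one F2. These are diastereomers and are separated on silica, and the route is rejoined at 7.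

Step 7. Enolisation may go to the γ-methyl, the seven-membered tether may close slowly, and a stepwise Mukaiyama–Michael path could give some exo-nitro isomer. Fallback: starting from 11, use the known amine-mediated enone–nitroalkene [4+2] cycloaddition (aminodiene activation; pyrrolidine, toluene, 40 °C, then aqueous AcOH) to obtain the desilylated cycloadduct, the endo-nitro norbornanone F3. This ketone has only one enolisable α-carbon (C7; C5 is a bridgehead) and is silylated (TIPSOTf, Et3N, then aqueous NaHCO3 work-up, which also returns any silyl nitronate to the nitro group) to rejoin the route at 13.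

Step 9 (the proposed new step). The nitrosating agent may attack the enol ether at C7, or the shift may lose out to substitution at C9. Fallback with known chemistry: starting from 14, hydrolyse the enol ether (aqueous HCl, THF) to the endo-amino norbornanone F4 and run a classical Demjanov deamination (NaNO2, aqueous AcOH, 0 °C). Wagner–Meerwein shift of C4 to C9 gives the tertiary C8 cation, which loses the acidic H on C7 to form the enone directly (DBU to conjugate any exocyclic or β,γ-alkene isomer). This rejoins the route at 16.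

**Further compounds**
F1 | step 2 | (R)-4-acetyl-3,4-dimethylcyclopent-2-en-1-one | O=C1C=C(C)[C@](C)(C(C)=O)C1
F2 | step 2 | (4R)-4-[(3R)-3-hydroxy-4,4-dimethylhex-5-enoyl]-3,4-dimethylcyclopent-2-en-1-one | O=C1C=C(C)[C@](C)(C(=O)C[C@@H](O)C(C)(C)C=C)C1
F3 | step 7 | endo-nitro norbornanone (13 with C6=O and C7H2 in place of the silyl enol ether) | C[C@@]12CC(=O)[C@H]3[C@]1(C)[C@H](OC(=O)C=C(C)C)C[C@@H](OC(=O)C=C(C)C)C(C)(C)[C@H]3[C@@H]2[N+](=O)[O-]
F4 | step 9 | endo-amino norbornanone (14 with C6=O and C7H2 in place of the silyl enol ether) | C[C@@]12CC(=O)[C@H]3[C@]1(C)[C@H](OC(=O)C=C(C)C)C[C@@H](OC(=O)C=C(C)C)C(C)(C)[C@H]3[C@@H]2N
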